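**Plan**

The ring C3a–C4–C5–C6–C7–C7a of the target is a resorcinol nucleus (oxygens at C4 and C7a) that carries one more oxygen at C7, para to the C4 oxygen, and two more hydrogens at C5/C6, so the carbocycle can be carried as a flat, symmetric phenol until late.
Retrosynthetic cuts, in order: the ester C–O bond; the C7 carbinol and the C5–C6 single bond back to the 7,7-dimethoxy dienone; its two C7–O bonds (dearomatisation of the 4-hydroxy-2,3-dihydrobenzofuran); O1–C2′ (phenoxide/epoxide); C3′–C3a (aryl Grignard/epoxy triflate); then C2=C3 (Wittig) and C3–C4/C4–C5 (nitrile alkylation) of the chain.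
Forward: nerol is extended to the (2E,6E,10Z)-C15 hydroxy ester, epoxidised, and joined as its triflate to 2-metalated resorcinol bis(allyl ether); deallylation closes the dihydrofuran ring, and the carbocycle itself is never built, only dearomatised and trimmed.
Stereochemistry: C10 and C2′ come from Sharpless epoxidation (D-(−)-tartrate) of the (Z)-allylic alcohol followed by invertive 5-exo opening at C2′; C7 comes from a catalyst-controlled CBS reduction.
Alkene geometry: 6E comes from SeO2 oxidation at the (E)-methyl group, 2E from the stabilised ylide, and the (Z)-alkene of nerol is what becomes the cis-epoxide.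

Key step: step 14

Remark: ring atoms are numbered as in 2,3-dihydro-1-benzofuran (O1, C2′, C3′, C3a, C4–C7, C7a) and chain atoms as in the undeca-2,6-dienoate (C1–C10). Compounds 22–25 are one tautomerisation or elimination away from arenes and are assumed to need base-free handling.

**Route**

Step 1
Reactants: 1 nerol, (2Z)-3,7-dimethylocta-2,6-dien-1-ol
Product: 2 tert-butyl{[(2Z)-3,7-dimethylocta-2,6-dien-1-yl]oxy}dimethylsilane
Conditions: TBSCl, imidazole, CH2Cl2, 0 °C → rt
Reagents that add atoms: tert-butyldimethylsilyl chloride, CC(C)(C)[Si](C)(C)Cl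
Why: Standard silylation of a primary allylic alcohol masks the C1 hydroxyl so that the allylic oxidation, bromination and carbanion steps act only at the far end of the chain; no stereocentre is involved.

Step 2
Reactants: 2 tert-butyl{[(2Z)-3,7-dimethylocta-2,6-dien-1-yl]oxy}dimethylsilane
Product: 3 (2E,6Z)-8-[(tert-butyldimethylsilyl)oxy]-2,6-dimethylocta-2,6-dien-1-ol
Conditions: SeO2 (cat.), t-BuOOH, salicylic acid (cat.), CH2Cl2, 0 °C → rt
Reagents that add atoms: tert-butyl hydroperoxide, CC(C)(C)OO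
Why: Catalytic SeO2/t-BuOOH allylic oxidation (ene reaction, then [2,3]-shift) attacks the more electron-rich terminal trisubstituted alkene at its (E)-methyl group and should give the (E)-allylic alcohol, the oxygen-substituted alkene being deactivated.

Step 3
Reactants: 3 (2E,6Z)-8-[(tert-butyldimethylsilyl)oxy]-2,6-dimethylocta-2,6-dien-1-ol
Product: 4 {[(2Z,6E)-8-bromo-3,7-dimethylocta-2,6-dien-1-yl]oxy}(tert-butyl)dimethylsilane
Conditions: CBr4, PPh3, CH2Cl2, −20 → 0 °C
Reagents that add atoms: carbon tetrabromide, BrC(Br)(Br)Br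
Why: Appel bromination of a primary allylic alcohol proceeds by SN2 on the alkoxyphosphonium ion at low temperature, without allylic transposition or E/Z scrambling, and the neutral conditions spare the silyl ether.

Step 4
Reactants: 4 {[(2Z,6E)-8-bromo-3,7-dimethylocta-2,6-dien-1-yl]oxy}(tert-butyl)dimethylsilane
Product: 5 (4E,8Z)-10-[(tert-butyldimethylsilyl)oxy]-4,8-dimethyldeca-4,8-dienenitrile
Conditions: MeCN (5 equiv), n-BuLi (4.5 equiv), THF, −78 °C; then 4, −78 → −30 °C
Reagents that add atoms: acetonitrile, CC#N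
Why: SN2 alkylation of excess lithioacetonitrile by the primary allylic bromide adds the two carbons that become C4 and C3 of the target chain, the excess of nucleophile suppressing double alkylation.

Step 5
Reactants: 5 (4E,8Z)-10-[(tert-butyldimethylsilyl)oxy]-4,8-dimethyldeca-4,8-dienenitrile
Product: 7 (4E,8Z)-10-[(tert-butyldimethylsilyl)oxy]-4,8-dimethyldeca-4,8-dienal, via N-alumino aldimine 6 (not isolated)
Conditions: DIBAL-H, CH2Cl2, −78 °C; then aq. Rochelle salt, rt
Reagents that add atoms: water, O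
Why: Partial reduction of a nitrile with DIBAL-H stops at the N-alumino aldimine, which is hydrolysed on work-up to the aldehyde while the silyl ether and both alkenes are untouched.

Step 6
Reactants: 7 (4E,8Z)-10-[(tert-butyldimethylsilyl)oxy]-4,8-dimethyldeca-4,8-dienal; 8 methyl 2-(triphenyl-λ5-phosphanylidene)propanoate
Product: 9 methyl (2E,6E,10Z)-12-[(tert-butyldimethylsilyl)oxy]-2,6,10-trimethyldodeca-2,6,10-trienoate
Conditions: CH2Cl2, rt
Reagents that add atoms: none
Why: Wittig olefination with a stabilised α-branched ylide is under thermodynamic control at the oxaphosphetane stage and should give the (E)-trisubstituted enoate C2=C3.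

Step 7
Reactants: 9 methyl (2E,6E,10Z)-12-[(tert-butyldimethylsilyl)oxy]-2,6,10-trimethyldodeca-2,6,10-trienoate
Product: 10 methyl (2E,6E,10Z)-12-hydroxy-2,6,10-trimethyldodeca-2,6,10-trienoate
Conditions: CSA (10 mol %), MeOH, 0 °C → rt
Reagents that add atoms: none
Why: Acid-catalysed methanolysis removes the primary silyl ether, while the methyl ester is degenerate towards methanol and the trisubstituted alkenes are inert to catalytic acid at this temperature.

Step 8
Reactants: 10 methyl (2E,6E,10Z)-12-hydroxy-2,6,10-trimethyldodeca-2,6,10-trienoate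
Product: 11 methyl (2E,6E)-9-[(2S,3R)-3-(hydroxymethyl)-2-methyloxiran-2-yl]-2,6-dimethylnona-2,6-dienoate
Conditions: Ti(OiPr)4 (10 mol %), D-(−)-diethyl tartrate (12 mol %), t-BuOOH, 4 Å MS, CH2Cl2, −20 °C
Reagents that add atoms: tert-butyl hydroperoxide, CC(C)(C)OO
Why: Sharpless asymmetric epoxidation is directed by the allylic hydroxyl, so only the C10=C11 alkene reacts, and with the D-(−)-tartrate ligand the (Z)-alcohol should give the (2S,3R)-oxirane, which fixes the tertiary C–O centre (C10 of the target, S) and the oxirane CH that is inverted in step 13.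

Step 9
Reactants: 11 methyl (2E,6E)-9-[(2S,3R)-3-(hydroxymethyl)-2-methyloxiran-2-yl]-2,6-dimethylnona-2,6-dienoate
Product: 12 methyl (2E,6E)-2,6-dimethyl-9-[(2S,3R)-2-methyl-3-{[(trifluoromethanesulfonyl)oxy]methyl}oxiran-2-yl]nona-2,6-dienoate
Conditions: Tf2O, 2,6-lutidine, CH2Cl2, −78 °C; cold work-up, used at once
Reagents that add atoms: trifluoromethanesulfonic anhydride, O=S(=O)(OS(=O)(=O)C(F)(F)F)C(F)(F)F
Why: O-Sulfonylation of the primary alcohol with a hindered pyridine base at −78 °C gives the epoxy triflate without touching either oxirane stereocentre and provides a leaving group reactive enough for C–C coupling below −30 °C.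

Step 10
Reactants: 13 resorcinol, benzene-1,3-diol
Product: 14 2-iodobenzene-1,3-diol
Conditions: I2, NaHCO3, H2O, 0 °C → rt
Reagents that add atoms: iodine, II
Why: Electrophilic iodination of resorcinol in aqueous bicarbonate is known to occur at C2, between the two hydroxyl groups, and marks the carbon that becomes C3a.

Step 11
Reactants: 14 2-iodobenzene-1,3-diol
Product: 15 2-iodo-1,3-bis(prop-2-en-1-yloxy)benzene
Conditions: allyl bromide, K2CO3, DMF, rt → 50 °C
Reagents that add atoms: allyl bromide, C=CCBr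
Why: Williamson O-allylation gives two ethers that withstand organomagnesium chemistry and can later be removed under basic, non-acidic conditions, which the epoxide requires.

Step 12
Reactants: 15 2-iodo-1,3-bis(prop-2-en-1-yloxy)benzene; 12 methyl (2E,6E)-2,6-dimethyl-9-[(2S,3R)-2-methyl-3-{[(trifluoromethanesulfonyl)oxy]methyl}oxiran-2-yl]nona-2,6-dienoate
Product: 17 methyl (2E,6E)-9-[(2S,3R)-3-{[2,6-bis(prop-2-en-1-yloxy)phenyl]methyl}-2-methyloxiran-2-yl]-2,6-dimethylnona-2,6-dienoate, via aryl Grignard 16 (not isolated)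
Conditions: 15 (1.6 equiv), i-PrMgCl·LiCl, THF, −15 °C → rt; then CuBr·SMe2 (15 mol %), 12, THF, −78 → −30 °C
Reagents that add atoms: none
Why: Iodine–magnesium exchange gives the 2,6-dialkoxyphenyl Grignard reagent, and copper-catalysed Kumada-type alkylation of a Grignard reagent by a primary triflate is fast at −78 °C, where the ester and the oxirane (hindered at both carbons by the adjacent quaternary centre) should not compete, so the C3′–C3a bond forms by SN2 at the CH2 group with both stereocentres untouched.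

Step 13
Reactants: 17 methyl (2E,6E)-9-[(2S,3R)-3-{[2,6-bis(prop-2-en-1-yloxy)phenyl]methyl}-2-methyloxiran-2-yl]-2,6-dimethylnona-2,6-dienoate
Product: 19 methyl (2E,6E,10S)-10-hydroxy-10-[(2S)-4-hydroxy-2,3-dihydro-1-benzofuran-2-yl]-2,6-dimethylundeca-2,6-dienoate, via epoxy resorcinol 18 (not isolated)
Conditions: Pd(PPh3)4 (5 mol %), K2CO3, MeOH, Ar, rt → 40 °C
Reagents that add atoms: none
Why: Pd(0)-catalysed transfer of the allyl groups to methanol (Tsuji–Trost deallylation) frees the phenoxide, which opens the oxirane by 5-exo-tet attack at the secondary carbon with inversion (basic medium, so no 6-endo attack at the tertiary carbon), setting C2′ as S while C10 keeps the S configuration from step 8.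

Step 14
Reactants: 19 methyl (2E,6E,10S)-10-hydroxy-10-[(2S)-4-hydroxy-2,3-dihydro-1-benzofuran-2-yl]-2,6-dimethylundeca-2,6-dienoate
Product: 21 methyl (2E,6E,10S)-10-[(2S)-7,7-dimethoxy-4-oxo-2,3,4,7-tetrahydro-1-benzofuran-2-yl]-10-hydroxy-2,6-dimethylundeca-2,6-dienoate, via 7-methoxyphenol 20 (not isolated)
Conditions: PhI(OAc)2 (2.2 equiv), MeOH, 0 °C → rt
Reagents that add atoms: methanol, CO
Why: The phenol exchanges an acetate on iodine(III), methanol attacks the para carbon C7 as iodobenzene departs, and tautomerisation gives the 7-methoxy-4-phenol 20, which as a p-alkoxyphenol is oxidised faster than 19 by the second equivalent and takes up a second methanol at the same carbon, so both C7–O bonds form in one flask. The closest known reaction type is the λ3-iodane oxidation of para-unsubstituted phenols and of p-alkoxyphenols in methanol to p-quinone monoketals. No ring is closed and no stereocentre is created, and C2′ and C10 are not touched. The selectivity required is attack at C7 (para) and not at C5 (ortho) in the first oxidation: C7 is the open para position, C3a is blocked, the iodine-bearing oxygen shields C5, and para attack leads to the cross-conjugated dienone whose C4 carbonyl stays a vinylogous ester of O1; in the second oxidation the C7 methoxy group stabilises the cation and leaves no regiochemical choice. Because the arene derives from symmetric resorcinol, either oxygen could have become O1, so the C4-carbonyl/C7-ketal pattern follows from the substitution of the arene alone. The trisubstituted alkenes, the enoate and the tertiary alcohol should be inert to the oxidant, and the tertiary hydroxyl cannot add to C7 because that would place a bridgehead double bond at C7a.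

Step 15
Reactants: 21 methyl (2E,6E,10S)-10-[(2S)-7,7-dimethoxy-4-oxo-2,3,4,7-tetrahydro-1-benzofuran-2-yl]-10-hydroxy-2,6-dimethylundeca-2,6-dienoate
Product: 22 methyl (2E,6E,10S)-10-[(2S)-7,7-dimethoxy-4-oxo-2,3,4,5,6,7-hexahydro-1-benzofuran-2-yl]-10-hydroxy-2,6-dimethylundeca-2,6-dienoate
Conditions: [(Ph3P)CuH]6 (0.4 equiv), H2O (3 equiv), degassed PhMe, rt; pH 7 buffer work-up
Reagents that add atoms: none
Why: Conjugate reduction with Stryker's reagent delivers hydride to C6 of the unhindered cis-disubstituted enone, whereas the tetrasubstituted, oxygen-deactivated C3a=C7a bond, the chain enoate and the isolated alkenes react far more slowly, and protonation of the copper enolate by water under neutral conditions avoids loss of methanol towards the arene.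

Step 16
Reactants: 22 methyl (2E,6E,10S)-10-[(2S)-7,7-dimethoxy-4-oxo-2,3,4,5,6,7-hexahydro-1-benzofuran-2-yl]-10-hydroxy-2,6-dimethylundeca-2,6-dienoate
Product: 23 methyl (2E,6E,10S)-10-[(2S)-4,7-dioxo-2,3,4,5,6,7-hexahydro-1-benzofuran-2-yl]-10-hydroxy-2,6-dimethylundeca-2,6-dienoate
Conditions: SiO2, 10% aq. oxalic acid, CH2Cl2, 0 °C → rt; filtration, used at once
Reagents that add atoms: water, O
Why: Mild acid-catalysed ketal hydrolysis (capture of the oxocarbenium ion by water) should be much faster than acid-catalysed enolisation of the two ketones, so the 2-alkoxy-ene-1,4-dione is expected before it can tautomerise to the hydroquinone, provided base is excluded.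

Step 17
Reactants: 23 methyl (2E,6E,10S)-10-[(2S)-4,7-dioxo-2,3,4,5,6,7-hexahydro-1-benzofuran-2-yl]-10-hydroxy-2,6-dimethylundeca-2,6-dienoate
Product: 24 methyl (2E,6E,10S)-10-hydroxy-10-[(2S,7R)-7-hydroxy-4-oxo-2,3,4,5,6,7-hexahydro-1-benzofuran-2-yl]-2,6-dimethylundeca-2,6-dienoate
Conditions: (S)-2-methyl-CBS-oxazaborolidine (0.5 equiv), catecholborane (2.5 equiv), PhMe, −78 °C; MeOH quench, pH 7 buffer
Reagents that add atoms: none
Why: Corey–Bakshi–Shibata reduction should select the C7 ketone over the vinylogous-ester carbonyl C4, and the (S)-oxazaborolidine, treating the substituted sp2 carbon C7a as the large group and C6H2 as the small one (as with 2-substituted cyclohex-2-enones), should deliver hydride to give the (7R)-alcohol under catalyst control, far from C2′.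

Step 18
Reactants: 24 methyl (2E,6E,10S)-10-hydroxy-10-[(2S,7R)-7-hydroxy-4-oxo-2,3,4,5,6,7-hexahydro-1-benzofuran-2-yl]-2,6-dimethylundeca-2,6-dienoate
Product: 25 (2E,6E,10S)-10-hydroxy-10-[(2S,7R)-7-hydroxy-4-oxo-2,3,4,5,6,7-hexahydro-1-benzofuran-2-yl]-2,6-dimethylundeca-2,6-dienoic acid
Conditions: Me3SnOH, 1,2-dichloroethane, 70 °C; then aq. KHSO4, 0 °C
Reagents that add atoms: trimethyltin hydroxide, C[Sn](C)(C)O
Why: Trimethyltin hydroxide cleaves methyl esters under near-neutral conditions by tin-assisted delivery of hydroxide to the ester carbonyl, which should spare the acid- and base-sensitive 7-hydroxy-4-oxo ring and the tertiary alcohol.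

**Compound list**

1 | nerol, (2Z)-3,7-dimethylocta-2,6-dien-1-ol | CC(C)=CCC/C(C)=C\CO | starting material
2 | tert-butyl{[(2Z)-3,7-dimethylocta-2,6-dien-1-yl]oxy}dimethylsilane | CC(C)=CCC/C(C)=C\CO[Si](C)(C)C(C)(C)C | intermediate
3 | (2E,6Z)-8-[(tert-butyldimethylsilyl)oxy]-2,6-dimethylocta-2,6-dien-1-ol | OC/C(C)=C/CC/C(C)=C\CO[Si](C)(C)C(C)(C)C | intermediate
4 | {[(2Z,6E)-8-bromo-3,7-dimethylocta-2,6-dien-1-yl]oxy}(tert-butyl)dimethylsilane | BrC/C(C)=C/CC/C(C)=C\CO[Si](C)(C)C(C)(C)C | intermediate
5 | (4E,8Z)-10-[(tert-butyldimethylsilyl)oxy]-4,8-dimethyldeca-4,8-dienenitrile | N#CCC/C(C)=C/CC/C(C)=C\CO[Si](C)(C)C(C)(C)C | intermediate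
6 | (4E,8Z)-N-[bis(2-methylpropyl)alumanyl]-10-[(tert-butyldimethylsilyl)oxy]-4,8-dimethyldeca-4,8-dien-1-imine | CC(C)C[Al](CC(C)C)N=CCC/C(C)=C/CC/C(C)=C\CO[Si](C)(C)C(C)(C)C | intermediate
7 | (4E,8Z)-10-[(tert-butyldimethylsilyl)oxy]-4,8-dimethyldeca-4,8-dienal | O=CCC/C(C)=C/CC/C(C)=C\CO[Si](C)(C)C(C)(C)C | intermediate
8 | methyl 2-(triphenyl-λ5-phosphanylidene)propanoate | COC(=O)C(C)=P(c1ccccc1)(c1ccccc1)c1ccccc1 | starting material
9 | methyl (2E,6E,10Z)-12-[(tert-butyldimethylsilyl)oxy]-2,6,10-trimethyldodeca-2,6,10-trienoate | COC(=O)/C(C)=C/CC/C(C)=C/CC/C(C)=C\CO[Si](C)(C)C(C)(C)C | intermediate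
10 | methyl (2E,6E,10Z)-12-hydroxy-2,6,10-trimethyldodeca-2,6,10-trienoate | COC(=O)/C(C)=C/CC/C(C)=C/CC/C(C)=C\CO | intermediate
11 | methyl (2E,6E)-9-[(2S,3R)-3-(hydroxymethyl)-2-methyloxiran-2-yl]-2,6-dimethylnona-2,6-dienoate | COC(=O)/C(C)=C/CC/C(C)=C/CC[C@]1(C)O[C@@H]1CO | intermediate
12 | methyl (2E,6E)-2,6-dimethyl-9-[(2S,3R)-2-methyl-3-{[(trifluoromethanesulfonyl)oxy]methyl}oxiran-2-yl]nona-2,6-dienoate | COC(=O)/C(C)=C/CC/C(C)=C/CC[C@]1(C)O[C@@H]1COS(=O)(=O)C(F)(F)F | intermediate
13 | resorcinol, benzene-1,3-diol | Oc1cccc(O)c1 | starting material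
14 | 2-iodobenzene-1,3-diol | Oc1cccc(O)c1I | intermediate
15 | 2-iodo-1,3-bis(prop-2-en-1-yloxy)benzene | C=CCOc1cccc(OCC=C)c1I | intermediate
16 | [2,6-bis(prop-2-en-1-yloxy)phenyl]magnesium chloride | C=CCOc1cccc(OCC=C)c1[Mg]Cl | intermediate
17 | methyl (2E,6E)-9-[(2S,3R)-3-{[2,6-bis(prop-2-en-1-yloxy)phenyl]methyl}-2-methyloxiran-2-yl]-2,6-dimethylnona-2,6-dienoate | COC(=O)/C(C)=C/CC/C(C)=C/CC[C@]1(C)O[C@@H]1Cc1c(OCC=C)cccc1OCC=C | intermediate
18 | methyl (2E,6E)-9-{(2S,3R)-3-[(2,6-dihydroxyphenyl)methyl]-2-methyloxiran-2-yl}-2,6-dimethylnona-2,6-dienoate | COC(=O)/C(C)=C/CC/C(C)=C/CC[C@]1(C)O[C@@H]1Cc1c(O)cccc1O | intermediate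
19 | methyl (2E,6E,10S)-10-hydroxy-10-[(2S)-4-hydroxy-2,3-dihydro-1-benzofuran-2-yl]-2,6-dimethylundeca-2,6-dienoate | COC(=O)/C(C)=C/CC/C(C)=C/CC[C@](C)(O)[C@@H]1Cc2c(O)cccc2O1 | intermediate
20 | methyl (2E,6E,10S)-10-hydroxy-10-[(2S)-4-hydroxy-7-methoxy-2,3-dihydro-1-benzofuran-2-yl]-2,6-dimethylundeca-2,6-dienoate | COC(=O)/C(C)=C/CC/C(C)=C/CC[C@](C)(O)[C@@H]1Cc2c(O)ccc(OC)c2O1 | intermediate
21 | methyl (2E,6E,10S)-10-[(2S)-7,7-dimethoxy-4-oxo-2,3,4,7-tetrahydro-1-benzofuran-2-yl]-10-hydroxy-2,6-dimethylundeca-2,6-dienoate | COC(=O)/C(C)=C/CC/C(C)=C/CC[C@](C)(O)[C@@H]1CC2=C(O1)C(OC)(OC)C=CC2=O | intermediate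
22 | methyl (2E,6E,10S)-10-[(2S)-7,7-dimethoxy-4-oxo-2,3,4,5,6,7-hexahydro-1-benzofuran-2-yl]-10-hydroxy-2,6-dimethylundeca-2,6-dienoate | COC(=O)/C(C)=C/CC/C(C)=C/CC[C@](C)(O)[C@@H]1CC2=C(O1)C(OC)(OC)CCC2=O | intermediate
23 | methyl (2E,6E,10S)-10-[(2S)-4,7-dioxo-2,3,4,5,6,7-hexahydro-1-benzofuran-2-yl]-10-hydroxy-2,6-dimethylundeca-2,6-dienoate | COC(=O)/C(C)=C/CC/C(C)=C/CC[C@](C)(O)[C@@H]1CC2=C(O1)C(=O)CCC2=O | intermediate
24 | methyl (2E,6E,10S)-10-hydroxy-10-[(2S,7R)-7-hydroxy-4-oxo-2,3,4,5,6,7-hexahydro-1-benzofuran-2-yl]-2,6-dimethylundeca-2,6-dienoate | COC(=O)/C(C)=C/CC/C(C)=C/CC[C@](C)(O)[C@@H]1CC2=C(O1)[C@H](O)CCC2=O | intermediate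
25 | (2E,6E,10S)-10-hydroxy-10-[(2S,7R)-7-hydroxy-4-oxo-2,3,4,5,6,7-hexahydro-1-benzofuran-2-yl]-2,6-dimethylundeca-2,6-dienoic acid | OC(=O)/C(C)=C/CC/C(C)=C/CC[C@](C)(O)[C@@H]1CC2=C(O1)[C@H](O)CCC2=O | target

**Step count and risks**

Total step count: 18. Longest linear sequence: 16 steps (steps 1–9 and 12–18).

Step 16 is the most exposed. The risk is aromatisation: loss of methanol from the oxocarbenium ion, or double enolisation of the freed dione, may outrun clean hydrolysis. The fallback sets out from 22 and never isolates the dione. Ketal 22 is exposed to Noyori–Ikariya transfer-hydrogenation conditions [RuCl(p-cymene)((R,R)-TsDPEN), HCO2H/Et3N 5:2 with a little water, rt]. The acidic medium should hydrolyse the ketal and the ruthenium hydride should reduce the C7 ketone as it is released, so the dione does not accumulate. The (R,R)-ligand is chosen because the sp2 carbon C7a takes the place of the aryl group of an aryl ketone. The route is rejoined at 24 and no new compound is made (F0).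

Step 17 comes next. The risk is poor facial selectivity, reduction at the wrong carbonyl, or Lewis-acid-induced tautomerisation of 23 during the oxazaborolidine reduction. The fallback sets out from 23 with a Luche reduction (NaBH4, CeCl3·7H2O, MeOH, −78 °C), which should reduce only the C7 ketone but without facial control. It should give 24 together with its C7 epimer, methyl (2E,6E,10S)-10-hydroxy-10-[(2S,7S)-7-hydroxy-4-oxo-2,3,4,5,6,7-hexahydro-1-benzofuran-2-yl]-2,6-dimethylundeca-2,6-dienoate F1. The two are diastereomers and should be separable by chromatography. The epimer is inverted at C7 by a Mitsunobu reaction (4-nitrobenzoic acid, PPh3, DIAD, THF, 0 °C; the tertiary alcohol does not react) to methyl (2E,6E,10S)-10-hydroxy-2,6-dimethyl-10-{(2S,7R)-7-[(4-nitrobenzoyl)oxy]-4-oxo-2,3,4,5,6,7-hexahydro-1-benzofuran-2-yl}undeca-2,6-dienoate F2. Methanolysis of that ester (K2CO3, MeOH, 0 °C) returns to the route at 24.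

Step 18 is the third. The risk is dehydration of the 7-hydroxy enone towards the phenol, opening of the vinylogous ester, or incomplete cleavage of the hindered conjugated ester. The fallback sets out from 22, which has none of these weaknesses, and saponifies first (LiOH, THF/H2O, rt, then pH 4 buffer) to (2E,6E,10S)-10-[(2S)-7,7-dimethoxy-4-oxo-2,3,4,5,6,7-hexahydro-1-benzofuran-2-yl]-10-hydroxy-2,6-dimethylundeca-2,6-dienoic acid F3. The ketal is then hydrolysed as in step 16 to (2E,6E,10S)-10-[(2S)-4,7-dioxo-2,3,4,5,6,7-hexahydro-1-benzofuran-2-yl]-10-hydroxy-2,6-dimethylundeca-2,6-dienoic acid F4. This acid is reduced by the acid-tolerant Noyori–Ikariya transfer hydrogenation [RuCl(p-cymene)((R,R)-TsDPEN), HCO2H/Et3N], which arrives directly at 25.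

**Further compounds**

F0 | step 16 | none | none
F1 | step 17 | methyl (2E,6E,10S)-10-hydroxy-10-[(2S,7S)-7-hydroxy-4-oxo-2,3,4,5,6,7-hexahydro-1-benzofuran-2-yl]-2,6-dimethylundeca-2,6-dienoate | COC(=O)/C(C)=C/CC/C(C)=C/CC[C@](C)(O)[C@@H]1CC2=C(O1)[C@@H](O)CCC2=O
F2 | step 17 | methyl (2E,6E,10S)-10-hydroxy-2,6-dimethyl-10-{(2S,7R)-7-[(4-nitrobenzoyl)oxy]-4-oxo-2,3,4,5,6,7-hexahydro-1-benzofuran-2-yl}undeca-2,6-dienoate | COC(=O)/C(C)=C/CC/C(C)=C/CC[C@](C)(O)[C@@H]1CC2=C(O1)[C@H](OC(=O)c3ccc(cc3)[N+](=O)[O-])CCC2=O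
F3 | step 18 | (2E,6E,10S)-10-[(2S)-7,7-dimethoxy-4-oxo-2,3,4,5,6,7-hexahydro-1-benzofuran-2-yl]-10-hydroxy-2,6-dimethylundeca-2,6-dienoic acid | OC(=O)/C(C)=C/CC/C(C)=C/CC[C@](C)(O)[C@@H]1CC2=C(O1)C(OC)(OC)CCC2=O
F4 | step 18 | (2E,6E,10S)-10-[(2S)-4,7-dioxo-2,3,4,5,6,7-hexahydro-1-benzofuran-2-yl]-10-hydroxy-2,6-dimethylundeca-2,6-dienoic acid | OC(=O)/C(C)=C/CC/C(C)=C/CC[C@](C)(O)[C@@H]1CC2=C(O1)C(=O)CCC2=O
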